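I will rank the remedies for this flask by one number taken from its own readings, and I will trust nothing that number cannot reach.

common to all: substrate 0.50 M; free catalyst 25 mM

|  | temperature | remark | time |
|---|---|---|---|
| eta | 40 °C | the very flask that is asked about, followed so far |  |
| theta | 46 °C | run made earlier |  |
| flask | 40 °C |  | 20 min |

- eta (time / min: product / %): 0.833: 4.0; 2.50: 4.3; 4.00: 6.8; 6.00: 7.4; 10.0: 11.2; 12.0: 11.1
- theta (time / min: product / %): 0.833: 0; 2.50: 6.0; 4.00: 8.8; 6.00: 10.1; 10.0: 7.8; 12.0: 9.0

(each reading ± 1 percentage point)

- noon: at 20 min take out 90% of the product then present, then wait 40 min
- winter: at 20 min add free catalyst, 100% of the amount charged, then wait 40 min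
- summer: change nothing and wait 40 min more
- autumn: at 20 min raise the temperature by 20 K, then wait 40 min

- product taken out counts as made
- additions bring no volume worth counting

* product, in percent of the substrate first charged, at 20 min
* the remedy with the largest gain of product, or "none" below 2 percentage points (noon / winter / summer / autumn / none)
* product present, with what was taken out counted in, in percent of the substrate first charged, after noon
* product present, with what was taken out counted in, in percent of the substrate first charged, after autumn

The eta run, which is this flask followed so far, levels at 11.1% on the mean of its last two readings, each good to 1 percentage point. In moles that gives the purse, my name for the turnover number: product made per free catalyst charged, here 2.23. The hotter theta run levels lower than that, at 8.97% on the mean of its last three readings. These readings do not separate a dying catalyst from an equilibrium; I commit to the dying catalyst, and that is my choice. At the plateau 88.9% of the charge is still not product, so I freeze that rest as constant, and the rate becomes pseudo-first-order, following [free catalyst].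

The shortest time on my ladder is the life of free catalyst, 4.25 min as read from the reading at 4.00 min. The next is the asked time, 20 min, longer than that life: in my reckoning 0.904% of the free catalyst survives, product stands at 11.0%, and a tail of 0.1 points remains to be made. The longest is 38.1 min, the time my starting rate would need for the whole charge; in my reckoning this flask stops short of the whole charge because the life of free catalyst is shorter.

So waiting buys the tail, and so does noon, since my rate holds no term in product: 11.1% after noon. Autumn, in my reckoning, spends the tail at a smaller purse, as the lower level of the theta run suggests, which puts it between 11.0% and 11.1%. In my reckoning winter buys a new purse, 11 points, more than the 2 points threshold.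

The forecast gives 12.5% (11% to 14.5%), above my figure, with 12.7% after noon, 12.7% after autumn and winter as best: “Fresh catalyst restarts the reaction”.

The flask gives 11.2%, 11.3% after noon, 11.2% after autumn, and winter as best with a gain of 11 points.

    substrate → intermediate (k = 2.41 min⁻¹, Ea = 88.0 kJ mol⁻¹)
    free catalyst + intermediate → free catalyst + product (k = 1.19 L mol⁻¹ min⁻¹, Ea = 52.0 kJ mol⁻¹)
    free catalyst → spent catalyst (k = 0.227 min⁻¹, Ea = 78.0 kJ mol⁻¹)
    (constants at 40 °C)

In this flask at 20.0 min free catalyst stands at 1.07% of its charge, while 88.8% of the substrate charged waits as intermediate. A neighbour flask charged with 0.0063 M of free catalyst gets 2.81% from the purse, and at 20.0 min it holds 2.94%.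

All runs are calculated for an exercise, noise included.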